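**Plan**

1. Retrosynthetic cuts: first the C5 O–CH3 bond and the ring B O–Si bond, then ring A at C5–C6, C7–C8 and C4a–C5, which leaves a dihydropyranyl vinylketene (from diazoketone 25) and 1-methoxyalkyne 29. Further back come the acyl C–C bond at the enol ether carbon (ketene acetal phosphate of δ-lactone 17), the C3–C4 bond (imide enolate plus acrylate) and the C–C and C–O bonds of ring D (aryl propargyl ether).
2. Forward order: ring D is fused onto ring B (steps 1–6), the C3 stereocentre is set on an open chain (step 8), ring C is closed as a δ-lactone (step 10) and converted into the diazoacetyl dihydropyran (steps 11–13). Ring A is grown onto it last (step 15), followed by O-methylation and desilylation (steps 16–17).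
3. Stereochemistry: the only stereocentre, C3 (R), comes from the (R)-4-benzyloxazolidin-2-one-directed Michael addition of step 8 and takes part in no later bond formation.
4. Enabling feature: ring A is a pentasubstituted benzene with oxygen on C5, C7 and C8a, hydrogen on C8 and the prenyl group on C6 between the C5 and C7 oxygens. A vinylketene whose vinyl unit is the ring C enol ether (C4a=C8a–O1) and a prenyl-bearing 1-methoxyalkyne assemble exactly this pattern, the alkyne oxygen ending on C7 and the ketene oxygen on C5.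

Key step: step 15

Remark: isoflavan numbering (O1, C2, C3, C4, C4a, C5–C8, C8a; ring B primed; ring D is the dimethylpyran fused to ring B) is used for the chroman positions. Ar stands for 2,2-dimethyl-5-(triisopropylsilyloxy)-2H-chromen-8-yl. Compounds 10, 20 and 26 are assumed to be purchased.

**Route**

Step 1
Reactants: 1 2,4-dihydroxyphenylacetic acid
Product: 2 6-hydroxybenzofuran-2(3H)-one
Conditions: TsOH·H2O (cat.), toluene, reflux, azeotropic removal of water
Reagents that add atoms: none
Why: Acid-catalysed lactonisation can only engage the ortho hydroxyl, so the 2-OH and the carboxyl group are masked together and the 4-OH alone stays free.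

Step 2
Reactants: 2 6-hydroxybenzofuran-2(3H)-one
Product: 3 6-(triisopropylsilyloxy)benzofuran-2(3H)-one
Conditions: iPr3SiOTf, 2,6-lutidine, CH2Cl2, 0 °C
Reagents that add atoms: triisopropylsilyl trifluoromethanesulfonate, CC(C)[Si](C(C)C)(C(C)C)OS(=O)(=O)C(F)(F)F
Why: O-silylation of the single free phenol with a silyl triflate and a hindered, non-nucleophilic pyridine base should leave the aryl ester lactone closed.

Step 3
Reactants: 3 6-(triisopropylsilyloxy)benzofuran-2(3H)-one
Product: 4 methyl 2-[2-hydroxy-4-(triisopropylsilyloxy)phenyl]acetate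
Conditions: MeOH, Et3N (cat.), 25 °C
Reagents that add atoms: methanol, CO
Why: Base-catalysed transesterification in excess methanol opens the activated aryl ester lactone to the methyl ester and releases the ortho phenol, while triethylamine in methanol is too mild to cleave the bulky aryl silyl ether.

Step 4
Reactants: 4 methyl 2-[2-hydroxy-4-(triisopropylsilyloxy)phenyl]acetate; 5 3-chloro-3-methylbut-1-yne
Product: 6 methyl 2-[2-(2-methylbut-3-yn-2-yloxy)-4-(triisopropylsilyloxy)phenyl]acetate
Conditions: DBU, CuCl2·2H2O (cat.), MeCN, 0 °C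
Reagents that add atoms: none
Why: Copper-catalysed O-propargylation of a phenol with a tertiary propargylic chloride proceeds through a copper allenylidene and should give the hindered aryl 1,1-dimethylpropargyl ether under mild base.

Step 5
Reactants: 6 methyl 2-[2-(2-methylbut-3-yn-2-yloxy)-4-(triisopropylsilyloxy)phenyl]acetate
Product: 8 methyl 2-[2,2-dimethyl-5-(triisopropylsilyloxy)-2H-chromen-8-yl]acetate, via allenylphenol 7 (not isolated)
Conditions: o-xylene, 140 °C
Reagents that add atoms: none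
Why: The aryl propargyl ether Claisen rearrangement can reach only the free ortho carbon between the two oxygens, and allenylphenol 7 should close to the 2,2-dimethylchromene (ring D) by 1,5-hydrogen shift and oxa-6π electrocyclisation.

Step 6
Reactants: 8 methyl 2-[2,2-dimethyl-5-(triisopropylsilyloxy)-2H-chromen-8-yl]acetate
Product: 9 2-[2,2-dimethyl-5-(triisopropylsilyloxy)-2H-chromen-8-yl]acetic acid
Conditions: LiOH·H2O, THF/H2O, 0 °C to 25 °C; then 1 M HCl to pH 4, 0 °C
Reagents that add atoms: lithium hydroxide, [Li+].[OH-]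
Why: Saponification of the unhindered methyl ester should be much faster than attack of hydroxide on the triisopropylsilyl aryl ether.

Step 7
Reactants: 9 2-[2,2-dimethyl-5-(triisopropylsilyloxy)-2H-chromen-8-yl]acetic acid; 10 (R)-4-benzyloxazolidin-2-one
Product: 12 (4R)-4-benzyl-3-(2-Ar-acetyl)oxazolidin-2-one, via mixed pivalic anhydride 11 (not isolated)
Conditions: tBuCOCl, Et3N, THF, −20 °C; then 10, LiCl, 25 °C
Reagents that add atoms: none
Why: N-acylation of the oxazolidinone by mixed anhydride 11 occurs at the less hindered arylacetyl carbonyl under LiCl/Et3N activation and needs no strong base.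

Step 8
Reactants: 12 (4R)-4-benzyl-3-(2-Ar-acetyl)oxazolidin-2-one; 13 tert-butyl acrylate
Product: 15 tert-butyl (4R)-4-Ar-5-[(4R)-4-benzyl-2-oxooxazolidin-3-yl]-5-oxopentanoate, via chlorotitanium enolate 14 (not isolated)
Conditions: TiCl4, Ti(OiPr)4, iPr2NEt, CH2Cl2, 0 °C; then 13, 0 °C
Reagents that add atoms: none
Why: Soft enolisation gives the chelated Z-configured titanium enolate 14, whose face on the side of the auxiliary benzyl group is blocked, so the acrylate adds to the open face and should set the (R) configuration of the future C3 (auxiliary-controlled titanium enolate Michael addition).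

Step 9
Reactants: 15 tert-butyl (4R)-4-Ar-5-[(4R)-4-benzyl-2-oxooxazolidin-3-yl]-5-oxopentanoate
Product: 16 tert-butyl (4R)-4-Ar-5-hydroxypentanoate
Conditions: LiBH4, MeOH (1 equiv), THF, 0 °C
Reagents that add atoms: none
Why: LiBH4 reduces the activated exocyclic imide carbonyl to the primary alcohol and spares the tert-butyl ester, releasing the auxiliary under conditions too weakly basic to epimerise the benzylic centre (reductive auxiliary cleavage).

Step 10
Reactants: 16 tert-butyl (4R)-4-Ar-5-hydroxypentanoate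
Product: 17 (5R)-5-Ar-tetrahydro-2H-pyran-2-one
Conditions: TsOH·H2O (cat.), toluene, 80 °C
Reagents that add atoms: none
Why: Acid-catalysed lactonisation of the δ-hydroxy tert-butyl ester with loss of isobutene closes the six-membered lactone (future ring C), and catalytic sulfonic acid in warm toluene is a medium in which 2,2-dimethylchromenes are themselves routinely formed, so ring D should survive.

Step 11
Reactants: 17 (5R)-5-Ar-tetrahydro-2H-pyran-2-one
Product: 19 (3R)-3-Ar-3,4-dihydro-2H-pyran-6-yl diphenyl phosphate, via potassium enolate 18 (not isolated)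
Conditions: KN(SiMe3)2, (PhO)2P(O)Cl, THF/HMPA, −78 °C
Reagents that add atoms: diphenyl phosphorochloridate, O=P(Cl)(Oc1ccccc1)Oc1ccccc1
Why: Kinetic deprotonation at the only α-methylene and O-phosphorylation of enolate 18 give the cyclic ketene acetal phosphate, which is easier to handle than the corresponding triflate (enol phosphate formation).

Step 12
Reactants: 19 (3R)-3-Ar-3,4-dihydro-2H-pyran-6-yl diphenyl phosphate; 20 tributyl(1-ethoxyvinyl)stannane
Product: 22 1-[(3R)-3-Ar-3,4-dihydro-2H-pyran-6-yl]ethanone, via ethoxyvinyl diene 21 (not isolated)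
Conditions: Pd(PPh3)4 (cat.), LiCl, THF, 65 °C; then 1 M HCl, THF, 0 °C
Reagents that add atoms: water, O
Why: Stille coupling of the ketene acetal phosphate gives diene 21, whose acyclic enol ether should be hydrolysed by cold dilute acid far faster than the ring enol ether, which in the product is deactivated by conjugation with the new carbonyl group.

Step 13
Reactants: 22 1-[(3R)-3-Ar-3,4-dihydro-2H-pyran-6-yl]ethanone
Product: 25 2-diazo-1-[(3R)-3-Ar-3,4-dihydro-2H-pyran-6-yl]ethanone, via lithium enolate 23 (not isolated), via trifluoroacetyl ketone 24 (not isolated)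
Conditions: LiN(SiMe3)2, THF, −78 °C; CF3CO2CH2CF3, −78 °C; aq. HCl quench; then MsN3, Et3N, H2O, MeCN, 25 °C
Reagents that add atoms: methanesulfonyl azide, CS(=O)(=O)N=[N+]=[N-]
Why: In this detrifluoroacetylative diazo transfer the kinetic methyl enolate 23 is acylated to the activated 1,3-diketone 24, which takes the diazo group from the sulfonyl azide and loses the trifluoroacetyl group, avoiding the dipolar cycloadditions that plague the acid chloride–diazomethane route to unsaturated diazoketones.

Step 14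
Reactants: 26 2-chloro-1,1-dimethoxyethane; 27 prenyl bromide
Product: 29 1-methoxy-5-methylhex-4-en-1-yne, via lithium methoxyacetylide 28 (not isolated)
Conditions: n-BuLi, Et2NH (3 equiv LiNEt2), THF, 0 °C; then 27, HMPA, −78 °C to 25 °C
Reagents that add atoms: none
Why: Two eliminations and a deprotonation of the chloroacetal give acetylide 28, which should be alkylated by the allylic bromide at its primary carbon in the presence of HMPA (acetylide alkylation), and the methyl ynol ether cannot fragment by retro-ene reaction at the temperature of step 15.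

Step 15
Reactants: 25 2-diazo-1-[(3R)-3-Ar-3,4-dihydro-2H-pyran-6-yl]ethanone; 29 1-methoxy-5-methylhex-4-en-1-yne
Product: 34 (3R)-3-Ar-7-methoxy-6-(3-methylbut-2-enyl)chroman-5-ol, via vinylketene 30 (not isolated), via vinylcyclobutenone 31 (not isolated), via dienylketene 32 (not isolated), via cyclohexadienone 33 (not isolated)
Conditions: 29 (3 equiv), hν (365 nm), ClCH2CH2Cl, 25 °C; then 80 °C
Reagents that add atoms: none
Why: Light-induced loss of N2 with Wolff shift of the dihydropyranyl group gives vinylketene 30, whose electrophilic carbonyl carbon (future C5) bonds to the nucleophilic prenyl-bearing carbon of ynol ether 29 while its CH (future C8) bonds to the methoxy-bearing carbon, so the [2+2] adduct is cyclobutenone 31. Warming opens 31 by 4π electrocyclic cleavage to dienylketene 32, and ring A closes by thermal disrotatory 6π electrocyclisation between the ketene carbon C5 and the enol ether β-carbon C4a, after which dienone 33 enolises to the C5 phenol. This is the Danheiser benzannulation of an α,β-unsaturated diazomethyl ketone with a 1-alkoxyalkyne, and the closest precedents are cycloalkenyl and 2-furyl diazoketones, of which the dihydropyranyl ketone is the non-aromatic oxygen analogue. No stereocentre is created, since the sp3 carbon C4a of 33 is lost on aromatisation, and C3 lies two bonds from the nearest reacting atom and carries no acidic hydrogen. The one regiochemical demand, prenyl on C6 between the two oxygens, is secured by the polarisation of the ynol ether, which delivers its oxygen-free carbon to the ketene carbonyl. Long-wavelength light is absorbed by the conjugated diazoketone but hardly by ring D, whose photochemical ring opening would in any case revert thermally.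

Step 16
Reactants: 34 (3R)-3-Ar-7-methoxy-6-(3-methylbut-2-enyl)chroman-5-ol
Product: 35 (3R)-3-Ar-5,7-dimethoxy-6-(3-methylbut-2-enyl)chroman
Conditions: MeI, K2CO3, acetone, 50 °C
Reagents that add atoms: iodomethane, CI
Why: Williamson O-methylation of the only free phenol under anhydrous carbonate conditions should not cleave the triisopropylsilyl aryl ether, so the ring B oxygen stays differentiated.

Step 17
Reactants: 35 (3R)-3-Ar-5,7-dimethoxy-6-(3-methylbut-2-enyl)chroman
Product: 36 Kanzonol I
Conditions: Bu4NF, AcOH, THF, 0 °C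
Reagents that add atoms: none
Why: Fluoride cleaves the aryl O–Si bond, and the acetic acid buffer protonates the phenoxide at once, so the prenyl and chromene alkenes and both methyl ethers should stay untouched (desilylation).

**Compound list**

1 | 2,4-dihydroxyphenylacetic acid | OC(=O)Cc1ccc(O)cc1O | starting material
2 | 6-hydroxybenzofuran-2(3H)-one | O=C1Cc2ccc(O)cc2O1 | intermediate
3 | 6-(triisopropylsilyloxy)benzofuran-2(3H)-one | O=C1Cc2ccc(O[Si](C(C)C)(C(C)C)C(C)C)cc2O1 | intermediate
4 | methyl 2-[2-hydroxy-4-(triisopropylsilyloxy)phenyl]acetate | COC(=O)Cc1ccc(O[Si](C(C)C)(C(C)C)C(C)C)cc1O | intermediate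
5 | 3-chloro-3-methylbut-1-yne | CC(C)(Cl)C#C | starting material
6 | methyl 2-[2-(2-methylbut-3-yn-2-yloxy)-4-(triisopropylsilyloxy)phenyl]acetate | COC(=O)Cc1ccc(O[Si](C(C)C)(C(C)C)C(C)C)cc1OC(C)(C)C#C | intermediate
7 | methyl 2-[2-hydroxy-3-(3-methylbuta-1,2-dien-1-yl)-4-(triisopropylsilyloxy)phenyl]acetate (allenylphenol) | COC(=O)Cc1ccc(O[Si](C(C)C)(C(C)C)C(C)C)c(C=C=C(C)C)c1O | intermediate
8 | methyl 2-[2,2-dimethyl-5-(triisopropylsilyloxy)-2H-chromen-8-yl]acetate | COC(=O)Cc1ccc(O[Si](C(C)C)(C(C)C)C(C)C)c2c1OC(C)(C)C=C2 | intermediate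
9 | 2-[2,2-dimethyl-5-(triisopropylsilyloxy)-2H-chromen-8-yl]acetic acid | OC(=O)Cc1ccc(O[Si](C(C)C)(C(C)C)C(C)C)c2c1OC(C)(C)C=C2 | intermediate
10 | (R)-4-benzyloxazolidin-2-one | O=C1N[C@H](Cc2ccccc2)CO1 | starting material
11 | mixed anhydride of 9 with pivalic acid | CC(C)(C)C(=O)OC(=O)Cc1ccc(O[Si](C(C)C)(C(C)C)C(C)C)c2c1OC(C)(C)C=C2 | intermediate
12 | (4R)-4-benzyl-3-(2-Ar-acetyl)oxazolidin-2-one | O=C(Cc1ccc(O[Si](C(C)C)(C(C)C)C(C)C)c2c1OC(C)(C)C=C2)N1[C@H](Cc2ccccc2)COC1=O | intermediate
13 | tert-butyl acrylate | C=CC(=O)OC(C)(C)C | starting material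
14 | Z-configured dichloro(isopropoxy)titanium enolate of 12 | CC(C)O[Ti](Cl)(Cl)O/C(=C\c1ccc(O[Si](C(C)C)(C(C)C)C(C)C)c2c1OC(C)(C)C=C2)N1[C@H](Cc2ccccc2)COC1=O | intermediate
15 | tert-butyl (4R)-4-Ar-5-[(4R)-4-benzyl-2-oxooxazolidin-3-yl]-5-oxopentanoate | CC(C)(C)OC(=O)CC[C@H](c1ccc(O[Si](C(C)C)(C(C)C)C(C)C)c2c1OC(C)(C)C=C2)C(=O)N1[C@H](Cc2ccccc2)COC1=O | intermediate
16 | tert-butyl (4R)-4-Ar-5-hydroxypentanoate | CC(C)(C)OC(=O)CC[C@H](c1ccc(O[Si](C(C)C)(C(C)C)C(C)C)c2c1OC(C)(C)C=C2)CO | intermediate
17 | (5R)-5-Ar-tetrahydro-2H-pyran-2-one | O=C1CC[C@H](c2ccc(O[Si](C(C)C)(C(C)C)C(C)C)c3c2OC(C)(C)C=C3)CO1 | intermediate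
18 | potassium enolate of 17 | [K+].[O-]C1=CC[C@H](c2ccc(O[Si](C(C)C)(C(C)C)C(C)C)c3c2OC(C)(C)C=C3)CO1 | intermediate
19 | (3R)-3-Ar-3,4-dihydro-2H-pyran-6-yl diphenyl phosphate | O=P(Oc1ccccc1)(Oc1ccccc1)OC1=CC[C@H](c2ccc(O[Si](C(C)C)(C(C)C)C(C)C)c3c2OC(C)(C)C=C3)CO1 | intermediate
20 | tributyl(1-ethoxyvinyl)stannane | CCCC[Sn](CCCC)(CCCC)C(=C)OCC | starting material
21 | (3R)-3-Ar-6-(1-ethoxyvinyl)-3,4-dihydro-2H-pyran | CCOC(=C)C1=CC[C@H](c2ccc(O[Si](C(C)C)(C(C)C)C(C)C)c3c2OC(C)(C)C=C3)CO1 | intermediate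
22 | 1-[(3R)-3-Ar-3,4-dihydro-2H-pyran-6-yl]ethanone | CC(=O)C1=CC[C@H](c2ccc(O[Si](C(C)C)(C(C)C)C(C)C)c3c2OC(C)(C)C=C3)CO1 | intermediate
23 | lithium enolate of 22 | [Li+].[O-]C(=C)C1=CC[C@H](c2ccc(O[Si](C(C)C)(C(C)C)C(C)C)c3c2OC(C)(C)C=C3)CO1 | intermediate
24 | 4,4,4-trifluoro-1-[(3R)-3-Ar-3,4-dihydro-2H-pyran-6-yl]butane-1,3-dione | O=C(CC(=O)C(F)(F)F)C1=CC[C@H](c2ccc(O[Si](C(C)C)(C(C)C)C(C)C)c3c2OC(C)(C)C=C3)CO1 | intermediate
25 | 2-diazo-1-[(3R)-3-Ar-3,4-dihydro-2H-pyran-6-yl]ethanone | [N-]=[N+]=CC(=O)C1=CC[C@H](c2ccc(O[Si](C(C)C)(C(C)C)C(C)C)c3c2OC(C)(C)C=C3)CO1 | intermediate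
26 | 2-chloro-1,1-dimethoxyethane | COC(CCl)OC | starting material
27 | prenyl bromide (1-bromo-3-methylbut-2-ene) | CC(C)=CCBr | starting material
28 | lithium methoxyacetylide | [Li]C#COC | intermediate
29 | 1-methoxy-5-methylhex-4-en-1-yne | COC#CCC=C(C)C | intermediate
30 | 2-[(3R)-3-Ar-3,4-dihydro-2H-pyran-6-yl]ethenone (vinylketene) | O=C=CC1=CC[C@H](c2ccc(O[Si](C(C)C)(C(C)C)C(C)C)c3c2OC(C)(C)C=C3)CO1 | intermediate
31 | 4-[(3R)-3-Ar-3,4-dihydro-2H-pyran-6-yl]-3-methoxy-2-(3-methylbut-2-enyl)cyclobut-2-en-1-one | COC1=C(CC=C(C)C)C(=O)C1C1=CC[C@H](c2ccc(O[Si](C(C)C)(C(C)C)C(C)C)c3c2OC(C)(C)C=C3)CO1 | intermediate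
32 | 4-[(3R)-3-Ar-3,4-dihydro-2H-pyran-6-yl]-3-methoxy-2-(3-methylbut-2-enyl)buta-1,3-dien-1-one, dihydropyranyl cis to the ketene carbon (dienylketene) | CO/C(=C/C1=CC[C@H](c2ccc(O[Si](C(C)C)(C(C)C)C(C)C)c3c2OC(C)(C)C=C3)CO1)C(CC=C(C)C)=C=O | intermediate
33 | (3R)-3-Ar-7-methoxy-6-(3-methylbut-2-enyl)-2,3,4,4a-tetrahydro-5H-chromen-5-one (transient, C4a unassigned) | COC1=C(CC=C(C)C)C(=O)C2C[C@H](c3ccc(O[Si](C(C)C)(C(C)C)C(C)C)c4c3OC(C)(C)C=C4)COC2=C1 | intermediate
34 | (3R)-3-Ar-7-methoxy-6-(3-methylbut-2-enyl)chroman-5-ol | COc1cc2c(c(O)c1CC=C(C)C)C[C@H](c1ccc(O[Si](C(C)C)(C(C)C)C(C)C)c3c1OC(C)(C)C=C3)CO2 | intermediate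
35 | (3R)-3-Ar-5,7-dimethoxy-6-(3-methylbut-2-enyl)chroman | COc1cc2c(c(OC)c1CC=C(C)C)C[C@H](c1ccc(O[Si](C(C)C)(C(C)C)C(C)C)c3c1OC(C)(C)C=C3)CO2 | intermediate
36 | Kanzonol I, 8-[(3R)-5,7-dimethoxy-6-(3-methylbut-2-enyl)chroman-3-yl]-2,2-dimethyl-2H-chromen-5-ol | COc1cc2c(c(OC)c1CC=C(C)C)C[C@H](c1ccc(O)c3c1OC(C)(C)C=C3)CO2 | target

**Step count and risks**

Total steps: 17. Longest linear sequence: 16 (steps 1–13 and 15–17; step 14 is the side branch).

Steps most likely to fail:

1. Step 15. Ring D may compete for the light and be degraded through its ring-opened form. The vinylketene may also be consumed by dimerisation or by acylating the product phenol before it meets the ynol ether. The fallback generates the same vinylketene thermally, without light, and sets out from 19. Negishi coupling of 19 with the Reformatsky reagent BrZnCH2CO2Et under Pd(PPh3)4 catalysis should give ethyl 2-[(3R)-3-Ar-3,4-dihydro-2H-pyran-6-yl]acetate F1. Saponification with LiOH and buffering to pH 5 gives 2-[(3R)-3-Ar-3,4-dihydro-2H-pyran-6-yl]acetic acid F2. 1-Chloro-N,N,2-trimethylprop-1-en-1-amine converts it under neutral conditions into 2-[(3R)-3-Ar-3,4-dihydro-2H-pyran-6-yl]acetyl chloride F3. Slow addition of F3 to Et3N and 29 in toluene at 80 °C dehydrochlorinates it to vinylketene 30, which follows the same cycloaddition and electrocyclic sequence, and the route is rejoined at 34.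

2. Step 12. Oxidative addition into the ketene acetal phosphate may be slow, with return of lactone by P–O cleavage, or the ring enol ether may be hydrolysed together with the ethoxyvinyl group. The fallback avoids the acidic hydrolysis and sets out from 19. Carbonylation (CO, MeOH, Et3N, Pd(PPh3)4, DMF) should give methyl (3R)-3-Ar-3,4-dihydro-2H-pyran-6-carboxylate F4. MeNH(OMe)·HCl with iPrMgCl in THF at −20 °C converts it into (3R)-N-methoxy-N-methyl-3-Ar-3,4-dihydro-2H-pyran-6-carboxamide F5. MeMgBr then gives the methyl ketone, and the route is rejoined at 22.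

3. Step 8. The stabilised arylacetyl titanium enolate may add sluggishly to the acrylate, facial selectivity may erode, or the Lewis acid may ionise the allylic aryl ether of ring D. The fallback sets the same centre by alkylation and sets out from 12. Treatment with NaN(SiMe3)2 and propargyl bromide in THF at −78 °C should give (4R)-4-benzyl-3-[(2R)-2-Ar-pent-4-ynoyl]oxazolidin-2-one F6 with the same facial sense. LiBH4 reduction gives (2R)-2-Ar-pent-4-yn-1-ol F7. Ruthenium vinylidene oxidative cyclisation (CpRuCl(PPh3)2 (cat.), N-hydroxysuccinimide, Bu4NBr, NaHCO3, DMF/H2O, 95 °C) turns the terminal alkyne carbon into the lactone carbonyl, and the route is rejoined at 17.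

**Further compounds**

F1 | step 15 | ethyl 2-[(3R)-3-Ar-3,4-dihydro-2H-pyran-6-yl]acetate | CCOC(=O)CC1=CC[C@H](c2ccc(O[Si](C(C)C)(C(C)C)C(C)C)c3c2OC(C)(C)C=C3)CO1
F2 | step 15 | 2-[(3R)-3-Ar-3,4-dihydro-2H-pyran-6-yl]acetic acid | OC(=O)CC1=CC[C@H](c2ccc(O[Si](C(C)C)(C(C)C)C(C)C)c3c2OC(C)(C)C=C3)CO1
F3 | step 15 | 2-[(3R)-3-Ar-3,4-dihydro-2H-pyran-6-yl]acetyl chloride | ClC(=O)CC1=CC[C@H](c2ccc(O[Si](C(C)C)(C(C)C)C(C)C)c3c2OC(C)(C)C=C3)CO1
F4 | step 12 | methyl (3R)-3-Ar-3,4-dihydro-2H-pyran-6-carboxylate | COC(=O)C1=CC[C@H](c2ccc(O[Si](C(C)C)(C(C)C)C(C)C)c3c2OC(C)(C)C=C3)CO1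
F5 | step 12 | (3R)-N-methoxy-N-methyl-3-Ar-3,4-dihydro-2H-pyran-6-carboxamide | CON(C)C(=O)C1=CC[C@H](c2ccc(O[Si](C(C)C)(C(C)C)C(C)C)c3c2OC(C)(C)C=C3)CO1
F6 | step 8 | (4R)-4-benzyl-3-[(2R)-2-Ar-pent-4-ynoyl]oxazolidin-2-one | C#CC[C@H](c1ccc(O[Si](C(C)C)(C(C)C)C(C)C)c2c1OC(C)(C)C=C2)C(=O)N1[C@H](Cc2ccccc2)COC1=O
F7 | step 8 | (2R)-2-Ar-pent-4-yn-1-ol | C#CC[C@H](c1ccc(O[Si](C(C)C)(C(C)C)C(C)C)c2c1OC(C)(C)C=C2)CO
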